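**Retrosynthetic overview**
- Gardenin C comes from 3'-benzyloxy-5,6,7,8,4',5'-hexamethoxyflavone by O-debenzylation, then chelation-controlled cleavage of the 5-OMe group.
- Ring C (the pyranone) is formed last, by I2/DMSO oxidative cyclisation of a 2'-hydroxychalcone; rings A and B come from simple benzene starting materials.
- The chalcone Cα–Cβ bond is the key bond: an intermolecular Claisen–Schmidt aldol condensation of 2'-hydroxy-3',4',5',6'-tetramethoxyacetophenone with 3-benzyloxy-4,5-dimethoxybenzaldehyde.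
- The ring A ketone comes from 2,3,4-trimethoxybenzaldehyde by two rounds of aryl oxygenation (Baeyer–Villiger; O-methylation, formylation, Baeyer–Villiger), then ortho C-acetylation.
- The ring B aldehyde comes from 5-bromovanillin by Cu-mediated hydroxylation, selective 4-O-methylation and O-benzylation.

Assumption: the target has no stereocentre, so "single enantiomer" calls for no stereocontrol; the only stereo-element on the route is the E alkene of the chalcone.

**Route**

Step 1
Reactants: 1 2,3,4-trimethoxybenzaldehyde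
Product: 3 2,3,4-trimethoxyphenol, via aryl formate 2 (not isolated)
Conditions: mCPBA (1.3 equiv), CH2Cl2, 0 °C → rt; aq. NaHCO3 wash; then K2CO3 (0.2 equiv), MeOH, rt
Reagents that add atoms: mCPBA (3-chloroperoxybenzoic acid), O=C(OO)c1cccc(Cl)c1
Why: Baeyer–Villiger (Dakin-type) oxidation in which the electron-rich aryl group migrates in preference to hydride, and base-catalysed methanolysis then frees the phenol from its formate.

Step 2
Reactants: 3 2,3,4-trimethoxyphenol
Product: 4 1,2,3,4-tetramethoxybenzene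
Conditions: MeI (1.5 equiv), K2CO3, acetone, reflux
Reagents that add atoms: iodomethane, CI
Why: Williamson ether synthesis, a simple SN2 O-methylation of the phenoxide.

Step 3
Reactants: 4 1,2,3,4-tetramethoxybenzene
Product: 6 2,3,4,5-tetramethoxybenzaldehyde, via aryl iminium chloride 5 (not isolated)
Conditions: POCl3 (1.5 equiv), DMF, 0 → 80 °C; then ice/H2O, rt
Reagents that add atoms: N,N-dimethylformamide, CN(C)C=O; water, O
Why: Vilsmeier–Haack formylation of a tetra-activated arene whose two free positions are equivalent by symmetry, so only one aldehyde can form once the iminium salt is hydrolysed.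

Step 4
Reactants: 6 2,3,4,5-tetramethoxybenzaldehyde
Product: 8 2,3,4,5-tetramethoxyphenol, via aryl formate 7 (not isolated)
Conditions: mCPBA (1.3 equiv), CH2Cl2, 0 °C → rt; aq. NaHCO3 wash; then K2CO3 (0.2 equiv), MeOH, rt, N2
Reagents that add atoms: mCPBA (3-chloroperoxybenzoic acid), O=C(OO)c1cccc(Cl)c1
Why: a second Baeyer–Villiger oxidation with aryl migration favoured by the ortho and para methoxy groups, followed by methanolysis of the formate.

Step 5
Reactants: 8 2,3,4,5-tetramethoxyphenol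
Product: 10 1-(2-hydroxy-3,4,5,6-tetramethoxyphenyl)ethan-1-one, via difluoroboron chelate 9 (not isolated)
Conditions: AcOH, BF3·OEt2 (3 equiv), 90 °C, N2; then H2O/MeOH, 60 °C
Reagents that add atoms: acetic acid, CC(=O)O
Why: BF3-mediated Friedel–Crafts (Fries-type) C-acetylation at the only free ring position, which lies ortho to the OH; the ketone is held as its difluoroboron chelate until hydrolysis.

Step 6
Reactants: 11 5-bromovanillin (3-bromo-4-hydroxy-5-methoxybenzaldehyde)
Product: 12 3,4-dihydroxy-5-methoxybenzaldehyde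
Conditions: NaOH (aq., 8 equiv), Cu powder (cat.), reflux, N2, 24 h; then HCl (aq.)
Reagents that add atoms: sodium hydroxide, [Na+].[OH-]
Why: copper-mediated Ullmann-type hydroxylation of the aryl bromide by hydroxide, the classical preparation of 5-hydroxyvanillin.

Step 7
Reactants: 12 3,4-dihydroxy-5-methoxybenzaldehyde
Product: 13 3-hydroxy-4,5-dimethoxybenzaldehyde
Conditions: Me2SO4 (1.1 equiv), Na2CO3, acetone, reflux
Reagents that add atoms: dimethyl sulfate, COS(=O)(=O)OC
Why: selective Williamson O-methylation, because the 4-OH para to the formyl group is the more acidic and is the one ionised by the weak base.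

Step 8
Reactants: 13 3-hydroxy-4,5-dimethoxybenzaldehyde
Product: 14 3-(benzyloxy)-4,5-dimethoxybenzaldehyde
Conditions: BnBr (1.2 equiv), K2CO3, DMF, 60 °C
Reagents that add atoms: benzyl bromide, BrCc1ccccc1
Why: Williamson O-benzylation masks the remaining phenol so that no phenoxide deactivates the aldehyde in the aldol step.

Step 9
Reactants: 10 1-(2-hydroxy-3,4,5,6-tetramethoxyphenyl)ethan-1-one; 14 3-(benzyloxy)-4,5-dimethoxybenzaldehyde
Product: 16 (E)-3-[3-(benzyloxy)-4,5-dimethoxyphenyl]-1-(2-hydroxy-3,4,5,6-tetramethoxyphenyl)prop-2-en-1-one, via aldol adduct 15 (not isolated)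
Conditions: KOH (50% aq., 10 equiv), EtOH, rt, 48 h; then HCl (aq.), 0 °C
Reagents that add atoms: none
Why: Claisen–Schmidt crossed aldol condensation in which the methyl ketone enolate adds to the non-enolisable aldehyde and the racemic carbinol of 15 is lost by E1cB dehydration to the thermodynamically favoured E enone.

Step 10
Reactants: 16 (E)-3-[3-(benzyloxy)-4,5-dimethoxyphenyl]-1-(2-hydroxy-3,4,5,6-tetramethoxyphenyl)prop-2-en-1-one
Product: 18 2-[3-(benzyloxy)-4,5-dimethoxyphenyl]-5,6,7,8-tetramethoxy-4H-chromen-4-one, via flavanone 17 (not isolated)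
Conditions: I2 (10 mol%), DMSO, 120 °C, 3 h; then aq. Na2S2O3
Reagents that add atoms: none
Why: iodine-catalysed oxidative cyclisation, an intramolecular oxa-Michael closure of ring C followed by iodine-mediated dehydrogenation with DMSO as terminal oxidant, which removes the racemic C2 centre of 17.

Step 11
Reactants: 18 2-[3-(benzyloxy)-4,5-dimethoxyphenyl]-5,6,7,8-tetramethoxy-4H-chromen-4-one
Product: 19 2-(3-hydroxy-4,5-dimethoxyphenyl)-5,6,7,8-tetramethoxy-4H-chromen-4-one
Conditions: H2 (1 atm), Pd/C (10 wt% Pd), EtOAc/MeOH 1:1, rt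
Reagents that add atoms: none
Why: catalytic hydrogenolysis cleaves the benzyl aryl ether, while the flavone enone and the methyl ethers are inert at 1 atm and rt.

Step 12
Reactants: 19 2-(3-hydroxy-4,5-dimethoxyphenyl)-5,6,7,8-tetramethoxy-4H-chromen-4-one
Product: 21 Gardenin C (5-hydroxy-2-(3-hydroxy-4,5-dimethoxyphenyl)-6,7,8-trimethoxy-4H-chromen-4-one), via dichloroboron chelate 20 (not isolated)
Conditions: BCl3 (1 M in CH2Cl2, 3 equiv), CH2Cl2, −20 → 0 °C; then MeOH, HCl (aq.), rt
Reagents that add atoms: none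
Why: chelation-controlled Lewis-acid demethylation, in which boron bound between the C4 carbonyl and the peri 5-OMe makes that methyl the only one open to SN2 attack by chloride at or below 0 °C.

**Compound list**
1 | 2,3,4-trimethoxybenzaldehyde | COc1ccc(C=O)c(OC)c1OC | starting material
2 | 2,3,4-trimethoxyphenyl formate | COc1ccc(OC=O)c(OC)c1OC | intermediate (not isolated)
3 | 2,3,4-trimethoxyphenol | COc1ccc(O)c(OC)c1OC | intermediate
4 | 1,2,3,4-tetramethoxybenzene | COc1ccc(OC)c(OC)c1OC | intermediate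
5 | N,N-dimethyl-(2,3,4,5-tetramethoxyphenyl)methaniminium chloride | C[N+](C)=Cc1cc(OC)c(OC)c(OC)c1OC.[Cl-] | intermediate (not isolated)
6 | 2,3,4,5-tetramethoxybenzaldehyde | COc1cc(C=O)c(OC)c(OC)c1OC | intermediate
7 | 2,3,4,5-tetramethoxyphenyl formate | COc1cc(OC=O)c(OC)c(OC)c1OC | intermediate (not isolated)
8 | 2,3,4,5-tetramethoxyphenol | COc1cc(O)c(OC)c(OC)c1OC | intermediate
9 | difluoroboron chelate of 10 (O,O-chelate through the phenolate and ketone oxygens) | CC1=[O+][B-](F)(F)Oc2c(OC)c(OC)c(OC)c(OC)c12 | intermediate (not isolated)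
10 | 1-(2-hydroxy-3,4,5,6-tetramethoxyphenyl)ethan-1-one | CC(=O)c1c(O)c(OC)c(OC)c(OC)c1OC | intermediate
11 | 5-bromovanillin (3-bromo-4-hydroxy-5-methoxybenzaldehyde) | COc1cc(C=O)cc(Br)c1O | starting material
12 | 3,4-dihydroxy-5-methoxybenzaldehyde (5-hydroxyvanillin) | COc1cc(C=O)cc(O)c1O | intermediate
13 | 3-hydroxy-4,5-dimethoxybenzaldehyde | COc1cc(C=O)cc(O)c1OC | intermediate
14 | 3-(benzyloxy)-4,5-dimethoxybenzaldehyde | COc1cc(C=O)cc(OCc2ccccc2)c1OC | intermediate
15 | racemic 3-[3-(benzyloxy)-4,5-dimethoxyphenyl]-3-hydroxy-1-(2-hydroxy-3,4,5,6-tetramethoxyphenyl)propan-1-one | COc1cc(C(O)CC(=O)c2c(O)c(OC)c(OC)c(OC)c2OC)cc(OCc2ccccc2)c1OC | intermediate (not isolated)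
16 | (E)-3-[3-(benzyloxy)-4,5-dimethoxyphenyl]-1-(2-hydroxy-3,4,5,6-tetramethoxyphenyl)prop-2-en-1-one | COc1cc(/C=C/C(=O)c2c(O)c(OC)c(OC)c(OC)c2OC)cc(OCc2ccccc2)c1OC | intermediate
17 | racemic 2-[3-(benzyloxy)-4,5-dimethoxyphenyl]-5,6,7,8-tetramethoxychroman-4-one | COc1cc(C2CC(=O)c3c(OC)c(OC)c(OC)c(OC)c3O2)cc(OCc2ccccc2)c1OC | intermediate (not isolated)
18 | 2-[3-(benzyloxy)-4,5-dimethoxyphenyl]-5,6,7,8-tetramethoxy-4H-chromen-4-one | COc1cc(-c2cc(=O)c3c(OC)c(OC)c(OC)c(OC)c3o2)cc(OCc2ccccc2)c1OC | intermediate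
19 | 2-(3-hydroxy-4,5-dimethoxyphenyl)-5,6,7,8-tetramethoxy-4H-chromen-4-one | COc1cc(-c2cc(=O)c3c(OC)c(OC)c(OC)c(OC)c3o2)cc(O)c1OC | intermediate
20 | dichloroboron chelate of the 5-O/4-carbonyl unit, with the 3'-oxygen as its dichloroboryl ether | COc1cc(C2=CC3=[O+][B-](Cl)(Cl)Oc4c(OC)c(OC)c(OC)c(O2)c34)cc(OB(Cl)Cl)c1OC | intermediate (not isolated)
21 | Gardenin C, 5-hydroxy-2-(3-hydroxy-4,5-dimethoxyphenyl)-6,7,8-trimethoxy-4H-chromen-4-one | COc1cc(-c2cc(=O)c3c(O)c(OC)c(OC)c(OC)c3o2)cc(O)c1OC | target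

**Summary**
Total step count: 12.
Longest linear sequence: 9 steps (steps 1–5 and 9–12, from 1); the ring B branch is 7 steps (steps 6–8 and 9–12, from 11).

**Steps most likely to fail, with fallbacks**

Step 6 (Cu-mediated hydroxylation; variable yield, reduction to vanillin, air-sensitive catechol product). The fallback sets out from 11 and comes back at 13, replacing steps 6 and 7. Compound 11 is O-methylated (MeI, K2CO3, DMF) to 3-bromo-4,5-dimethoxybenzaldehyde F1. Miyaura borylation of the C–Br bond (bis(pinacolato)diboron, PdCl2(dppf), KOAc, dioxane, 90 °C) then gives 3,4-dimethoxy-5-(4,4,5,5-tetramethyl-1,3,2-dioxaborolan-2-yl)benzaldehyde F2. Mild oxidation of the C–B bond (NaBO3·4H2O, THF/H2O, rt) delivers 13, and the route continues with step 8.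

Step 9 (aldol condensation of a hindered, electron-rich, fully substituted acetophenone; slow addition, partial closure to flavanone, Cannizzaro loss of 14). Any flavanone formed is harmless, since it is the intermediate of step 10. If conversion stays poor, the fallback swaps the aldol for a Claisen condensation; it sets out from 14 (with 10) and comes back at 18. Pinnick oxidation of 14 (NaClO2, NaH2PO4, 2-methyl-2-butene, t-BuOH/H2O) gives 3-(benzyloxy)-4,5-dimethoxybenzoic acid F3. Oxalyl chloride with cat. DMF in CH2Cl2 gives 3-(benzyloxy)-4,5-dimethoxybenzoyl chloride F4. The dianion of 10 (LiN(SiMe3)2, 3.2 equiv, THF, −78 °C) is C-acylated by F4 to give 1-[3-(benzyloxy)-4,5-dimethoxyphenyl]-3-(2-hydroxy-3,4,5,6-tetramethoxyphenyl)propane-1,3-dione F5. Acid-catalysed cyclodehydration (cat. H2SO4, AcOH, 95 °C) gives flavone 18 directly, skipping 16.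

Step 12 (selectivity of the demethylation; with the free 3'-OH borylated next to the 4'-OMe, over-cleavage on ring B or at C6 is possible). The fallback sets out from 19 and comes back at 21. The 3'-OH is acetylated (Ac2O, pyridine, rt) to 5-(5,6,7,8-tetramethoxy-4-oxo-4H-chromen-2-yl)-2,3-dimethoxyphenyl acetate F6, so ring B carries no Lewis-acid-binding phenoxide. The 5-OMe is then cleaved with AlCl3 in MeCN (rt → 50 °C, dilute HCl work-up) to 5-(5-hydroxy-6,7,8-trimethoxy-4-oxo-4H-chromen-2-yl)-2,3-dimethoxyphenyl acetate F7. Methanolysis of the acetate (K2CO3, MeOH, rt) gives 21.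

**Further compounds**
F1 | step 6 | 3-bromo-4,5-dimethoxybenzaldehyde | COc1cc(C=O)cc(Br)c1OC
F2 | step 6 | 3,4-dimethoxy-5-(4,4,5,5-tetramethyl-1,3,2-dioxaborolan-2-yl)benzaldehyde | COc1cc(C=O)cc(B2OC(C)(C)C(C)(C)O2)c1OC
F3 | step 9 | 3-(benzyloxy)-4,5-dimethoxybenzoic acid | COc1cc(C(=O)O)cc(OCc2ccccc2)c1OC
F4 | step 9 | 3-(benzyloxy)-4,5-dimethoxybenzoyl chloride | COc1cc(C(=O)Cl)cc(OCc2ccccc2)c1OC
F5 | step 9 | 1-[3-(benzyloxy)-4,5-dimethoxyphenyl]-3-(2-hydroxy-3,4,5,6-tetramethoxyphenyl)propane-1,3-dione | COc1cc(C(=O)CC(=O)c2c(O)c(OC)c(OC)c(OC)c2OC)cc(OCc2ccccc2)c1OC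
F6 | step 12 | 5-(5,6,7,8-tetramethoxy-4-oxo-4H-chromen-2-yl)-2,3-dimethoxyphenyl acetate | COc1cc(-c2cc(=O)c3c(OC)c(OC)c(OC)c(OC)c3o2)cc(OC(C)=O)c1OC
F7 | step 12 | 5-(5-hydroxy-6,7,8-trimethoxy-4-oxo-4H-chromen-2-yl)-2,3-dimethoxyphenyl acetate | COc1cc(-c2cc(=O)c3c(O)c(OC)c(OC)c(OC)c3o2)cc(OC(C)=O)c1OC
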